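The plan cuts the α-methylene ε-lactone (O, C12, C13, C14, C1, C15, C16; cembrane numbering) at O–C12 and C15–C1 and the 14-membered carbocycle at C3–C4. It exploits that C1 sits β to the C3 carbinol and that tertiary C12 adjoins oxygenated C11. An enantioselective redox-relay Heck alkenylation of an (E)-allylic alcohol with a pyruvate-derived enol triflate joins C15 to C1, sets C1 and unveils the C3 aldehyde; acid added to the same flask then lets the tert-butyl ester open an (11S,12S)-epoxide at C12, closing the lactone with inversion. The precursor is a linear epoxy allylic alcohol ending in an alkenyl bromide; Nozaki–Hiyama–Kishi ring closure finishes.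

Key step: step 8

Remark: target atoms carry cembranoid numbers (ring carbons C1–C14; C1 = ring CH bearing acrylate carbon C15; C3 = carbinol; C11 = acetoxy carbon; C12 = quaternary lactone carbon; C16 = lactone carbonyl; C17 = exocyclic methylene).
Remark: tert-butyl 2-oxopropanoate (tert-butyl pyruvate) is taken to be commercially available.

Step 1
Reactants: 1 geranyl bromide; 2 prop-1-ynylmagnesium bromide
Product: 3 (5E)-6,10-dimethylundeca-5,9-dien-2-yne
Conditions: CuI (5 mol %), THF, 0 °C to rt
Reagents that add atoms: none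
Why: Copper-catalysed SN2 coupling of an alkynyl Grignard reagent with a primary allylic bromide should give the skipped enyne with the (E)-alkene untouched.

Step 2
Reactants: 3 (5E)-6,10-dimethylundeca-5,9-dien-2-yne
Product: 4 (2E,5E)-2-bromo-6,10-dimethylundeca-2,5,9-triene
Conditions: Cp2Zr(H)Cl (2 equiv), THF, rt then 40 °C; N-bromosuccinimide, 0 °C
Reagents that add atoms: N-bromosuccinimide, O=C1CCC(=O)N1Br
Why: Hydrozirconation with excess Schwartz reagent adds H and Zr syn and, after equilibration, places zirconium on the methyl-bearing alkyne carbon; bromodezirconation with retention should then give the (E)-2-bromoalkene, the trisubstituted alkenes being inert (hydrozirconation–halogenation).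

Step 3
Reactants: 4 (2E,5E)-2-bromo-6,10-dimethylundeca-2,5,9-triene
Product: 5 (2E,6E,9E)-10-bromo-2,6-dimethylundeca-2,6,9-trien-1-ol
Conditions: SeO2 (0.2 equiv), t-BuOOH, salicylic acid (cat.), CH2Cl2, 0 °C to rt
Reagents that add atoms: tert-butyl hydroperoxide, CC(C)(C)OO (oxygen relayed through catalytic selenium dioxide, O=[Se]=O)
Why: Riley allylic oxidation (ene reaction, then [2,3]-sigmatropic shift) should attack the (E)-methyl group of the terminal, most electron-rich isopropylidene unit and deliver the (E)-allylic alcohol.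

Step 4
Reactants: 5 (2E,6E,9E)-10-bromo-2,6-dimethylundeca-2,6,9-trien-1-ol
Product: 6 [(2S,3S)-3-[(3E,6E)-7-bromo-3-methylocta-3,6-dien-1-yl]-2-methyloxiran-2-yl]methanol
Conditions: Ti(OiPr)4 (0.1 equiv), L-(+)-diethyl tartrate (0.12 equiv), t-BuOOH, 4 Å MS, CH2Cl2, −20 °C
Reagents that add atoms: tert-butyl hydroperoxide, CC(C)(C)OO
Why: Sharpless asymmetric epoxidation is directed by the allylic hydroxyl, so only the C11=C12 alkene should react; L-(+)-diethyl tartrate sets both epoxide carbons, (11S,12S), on the (E)-alkene.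

Step 5
Reactants: 6 [(2S,3S)-3-[(3E,6E)-7-bromo-3-methylocta-3,6-dien-1-yl]-2-methyloxiran-2-yl]methanol; 7 allylmagnesium bromide
Product: 9 (2S,3S)-2-(but-3-en-1-yl)-3-[(3E,6E)-7-bromo-3-methylocta-3,6-dien-1-yl]-2-methyloxirane, via epoxy triflate 8 (not isolated)
Conditions: Tf2O, 2,6-lutidine, CH2Cl2, −78 °C; crude triflate in Et2O, then 7, CuI (10 mol %), −78 to −30 °C
Reagents that add atoms: none
Why: The primary triflate should be displaced by the allylcopper species far faster than the trisubstituted epoxide or the alkenyl bromide can react (copper-catalysed Grignard–triflate coupling); no stereocentre is touched.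

Step 6
Reactants: 9 (2S,3S)-2-(but-3-en-1-yl)-3-[(3E,6E)-7-bromo-3-methylocta-3,6-dien-1-yl]-2-methyloxirane; 10 (2Z)-but-2-ene-1,4-diol
Product: 11 (2E)-5-[(2S,3S)-3-[(3E,6E)-7-bromo-3-methylocta-3,6-dien-1-yl]-2-methyloxiran-2-yl]pent-2-en-1-ol
Conditions: 10 (4 equiv), second-generation Hoveyda–Grubbs catalyst (5 mol %), CH2Cl2, 40 °C
Reagents that add atoms: none
Why: Olefin cross-metathesis should engage only the monosubstituted alkene and favour the (E)-allylic alcohol under thermodynamic control; any minor (Z)-isomer is removed on silver nitrate-impregnated silica.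

Step 7
Reactants: 12 tert-butyl 2-oxopropanoate
Product: 13 tert-butyl 2-{[(trifluoromethyl)sulfonyl]oxy}prop-2-enoate
Conditions: Tf2O, 2,6-di-tert-butyl-4-methylpyridine, CH2Cl2, −78 °C to rt
Reagents that add atoms: trifluoromethanesulfonic anhydride, O=S(=O)(OS(=O)(=O)C(F)(F)F)C(F)(F)F
Why: O-Triflation of the enol form of the α-keto ester with a hindered pyridine base should give the electron-poor alkenyl triflate (enol triflate formation).

Step 8
Reactants: 11 (2E)-5-[(2S,3S)-3-[(3E,6E)-7-bromo-3-methylocta-3,6-dien-1-yl]-2-methyloxiran-2-yl]pent-2-en-1-ol; 13 tert-butyl 2-{[(trifluoromethyl)sulfonyl]oxy}prop-2-enoate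
Product: 15 2-[(4R,7R)-7-[(1S,4E,7E)-8-bromo-1-hydroxy-4-methylnona-4,7-dien-1-yl]-7-methyl-3-methylidene-2-oxooxepan-4-yl]acetaldehyde, via epoxy aldehyde ester 14 (not isolated)
Conditions: 13 (1.5 equiv), Pd2(dba)3 (3 mol %), chiral 5-CF3-tBu-PyrOx ligand (8 mol %; the enantiomer that delivers to the Re face of C1), 2,6-di-tert-butyl-4-methylpyridine, 3 Å MS, DMA, rt; then CSA, CH2Cl2, 0 °C to rt, same flask
Reagents that add atoms: none
Why: Zerovalent palladium adds oxidatively to enol triflate 13, the (E)-C1=C2 alkene of 11 inserts syn with the alkenyl group going to C1 (the carbon remote from the hydroxyl), and β-hydride relay to C3 gives aldehyde 14; the closest known reaction type is the enantioselective redox-relay Heck alkenylation of alkenols with electron-poor alkenyl triflates. The added acid then protonates the epoxide and the ester carbonyl oxygen opens it at C12 with loss of isobutene, as in acid-mediated lactonisations of epoxy tert-butyl esters. The oxepanone ring closes in the 7-exo-tet mode. C1 is set by the chiral pyridine–oxazoline ligand (Re-face insertion gives 1R), C12 by stereospecific inversion of the (11S,12S)-epoxide from step 4, and C11 keeps its epoxide oxygen with retention. The step needs site selectivity in the insertion (secured by the polarised allylic alcohol alkene), chemoselectivity for the activated triflate over the unactivated alkenyl bromide (room temperature, N,N-ligand), and attack at tertiary C12 by the conjugated ester carbonyl in preference to the aldehyde oxygen or the C7=C8 alkene (secured by its higher Lewis basicity, the irreversible loss of isobutene and a mild Brønsted acid).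

Step 9
Reactants: 15 2-[(4R,7R)-7-[(1S,4E,7E)-8-bromo-1-hydroxy-4-methylnona-4,7-dien-1-yl]-7-methyl-3-methylidene-2-oxooxepan-4-yl]acetaldehyde
Product: 16 (1S,4E,7E)-8-bromo-4-methyl-1-[(2R,5R)-2-methyl-6-methylidene-7-oxo-5-(2-oxoethyl)oxepan-2-yl]nona-4,7-dien-1-yl acetate
Conditions: Ac2O, pyridine, DMAP (cat.), CH2Cl2, 0 °C
Reagents that add atoms: acetic anhydride, CC(=O)OC(C)=O
Why: Acylation of the only free hydroxyl (C11–OH) under nucleophilic catalysis should leave the aldehyde, the lactone and the stereocentres untouched.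

Step 10
Reactants: 16 (1S,4E,7E)-8-bromo-4-methyl-1-[(2R,5R)-2-methyl-6-methylidene-7-oxo-5-(2-oxoethyl)oxepan-2-yl]nona-4,7-dien-1-yl acetate
Product: 17 target
Conditions: CrCl2 (10 equiv), NiCl2 (0.1 equiv), DMSO–THF, 2 mM, rt to 50 °C
Reagents that add atoms: none
Why: In the Nozaki–Hiyama–Kishi reaction the nickel-catalysed formation of an alkenylchromium reagent from the (E)-alkenyl bromide (geometry retained) and its chemoselective addition to the aldehyde at high dilution should close the 14-membered ring; C3 is set under substrate control by the macrocyclic transition state, which is expected but not assured to favour (3S).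

Compound list
1 | geranyl bromide, (2E)-1-bromo-3,7-dimethylocta-2,6-diene | CC(C)=CCC/C(C)=C/CBr | starting material
2 | prop-1-ynylmagnesium bromide | CC#C[Mg]Br | starting material
3 | (5E)-6,10-dimethylundeca-5,9-dien-2-yne | CC(C)=CCC/C(C)=C/CC#CC | intermediate
4 | (2E,5E)-2-bromo-6,10-dimethylundeca-2,5,9-triene | CC(C)=CCC/C(C)=C/C/C=C(/Br)C | intermediate
5 | (2E,6E,9E)-10-bromo-2,6-dimethylundeca-2,6,9-trien-1-ol | OC/C(C)=C/CC/C(C)=C/C/C=C(/Br)C | intermediate
6 | [(2S,3S)-3-[(3E,6E)-7-bromo-3-methylocta-3,6-dien-1-yl]-2-methyloxiran-2-yl]methanol | OC[C@]1(C)O[C@H]1CC/C(C)=C/C/C=C(/Br)C | intermediate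
7 | allylmagnesium bromide | C=CC[Mg]Br | starting material
8 | [(2S,3S)-3-[(3E,6E)-7-bromo-3-methylocta-3,6-dien-1-yl]-2-methyloxiran-2-yl]methyl trifluoromethanesulfonate | O=S(=O)(OC[C@]1(C)O[C@H]1CC/C(C)=C/C/C=C(/Br)C)C(F)(F)F | intermediate (not isolated)
9 | (2S,3S)-2-(but-3-en-1-yl)-3-[(3E,6E)-7-bromo-3-methylocta-3,6-dien-1-yl]-2-methyloxirane | C=CCC[C@]1(C)O[C@H]1CC/C(C)=C/C/C=C(/Br)C | intermediate
10 | (2Z)-but-2-ene-1,4-diol | OC/C=C\CO | starting material
11 | (2E)-5-[(2S,3S)-3-[(3E,6E)-7-bromo-3-methylocta-3,6-dien-1-yl]-2-methyloxiran-2-yl]pent-2-en-1-ol | OC/C=C/CC[C@]1(C)O[C@H]1CC/C(C)=C/C/C=C(/Br)C | intermediate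
12 | tert-butyl 2-oxopropanoate | CC(=O)C(=O)OC(C)(C)C | starting material
13 | tert-butyl 2-{[(trifluoromethyl)sulfonyl]oxy}prop-2-enoate | C=C(OS(=O)(=O)C(F)(F)F)C(=O)OC(C)(C)C | intermediate
14 | tert-butyl (3R)-5-[(2S,3S)-3-[(3E,6E)-7-bromo-3-methylocta-3,6-dien-1-yl]-2-methyloxiran-2-yl]-2-methylidene-3-(2-oxoethyl)pentanoate | O=CC[C@@H](CC[C@]1(C)O[C@H]1CC/C(C)=C/C/C=C(/Br)C)C(=C)C(=O)OC(C)(C)C | intermediate (not isolated)
15 | 2-[(4R,7R)-7-[(1S,4E,7E)-8-bromo-1-hydroxy-4-methylnona-4,7-dien-1-yl]-7-methyl-3-methylidene-2-oxooxepan-4-yl]acetaldehyde | C=C1C(=O)O[C@](C)(CC[C@@H]1CC=O)[C@@H](O)CC/C(C)=C/C/C=C(/Br)C | intermediate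
16 | (1S,4E,7E)-8-bromo-4-methyl-1-[(2R,5R)-2-methyl-6-methylidene-7-oxo-5-(2-oxoethyl)oxepan-2-yl]nona-4,7-dien-1-yl acetate | C=C1C(=O)O[C@](C)(CC[C@@H]1CC=O)[C@@H](OC(C)=O)CC/C(C)=C/C/C=C(/Br)C | intermediate
17 | (1R,3S,4E,7E,11S,12R)-11-acetoxy-3-hydroxycembra-4,7,15(17)-trien-16,12-olide | C=C1C(=O)O[C@]2(C)CC[C@@H]1C[C@H](O)/C(C)=C/C/C=C(\C)CC[C@@H]2OC(C)=O | target

Total step count: 10. Longest linear sequence: 9 (steps 1–6, 8, 9, 10).

Steps most likely to fail

1. Step 8. The palladium catalyst may insert into the alkenyl bromide; the migratory insertion may lose site or facial selectivity; and, in the acid stage, the aldehyde oxygen or the C7=C8 alkene may capture the activated epoxide instead of the ester. The fallback makes the C15–C1 bond by conjugate addition, sets out from 11 and 13, and returns at 15. Alcohol 11 is oxidised with MnO2 (CH2Cl2) to the (2E)-enal F1. Triflate 13 is converted by Miyaura borylation (B2pin2, PdCl2(PPh3)2, PPh3, KOPh, toluene, 50 °C) into tert-butyl 2-(pinacolboryl)acrylate F2. Rhodium-catalysed asymmetric 1,4-addition of F2 to F1 ([RhCl(C2H4)2]2, 2,5-diphenylbicyclo[2.2.2]octa-2,5-diene as the enantiomer that delivers to the Re face of C1, KOH, dioxane–water) should give 14, now isolated. BF3·OEt2 (CH2Cl2, −78 °C), which also ties up the aldehyde oxygen, then closes the lactone to 15.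

2. Step 10. The alkenylchromium species may add to the aldehyde with poor facial selectivity, giving much of the C3 epimer. The fallback sets out from 16 and returns at 17. The ring-closed mixture of C3 epimers is oxidised with Dess–Martin periodinane to the macrocyclic enone F3. Reagent-controlled reduction with (R)-2-methyl-CBS-oxazaborolidine and catecholborane (toluene, −78 °C), in which the alkenyl side acts as the large group, should deliver the (3S)-alcohol 17.

3. Step 3. The oxidant may attack allylic positions of the internal C7=C8 alkene or over-oxidise the product. The fallback builds the (E)-allylic alcohol by degradation and olefination, sets out from 4, and returns at 5. Terminal-selective bromohydrin formation (N-bromosuccinimide, THF–water, 0 °C) gives bromohydrin F4, and K2CO3 in methanol closes it to the terminal epoxide F5. HIO4 in aqueous THF cleaves F5 to the aldehyde F6. Wittig olefination with ethyl 2-(triphenylphosphoranylidene)propanoate gives the (E)-enoate F7, and DIBAL-H (CH2Cl2, −78 °C) reduces it to 5.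

Further compounds
F1 | step 8 | (2E)-5-[(2S,3S)-3-[(3E,6E)-7-bromo-3-methylocta-3,6-dien-1-yl]-2-methyloxiran-2-yl]pent-2-enal | O=C/C=C/CC[C@]1(C)O[C@H]1CC/C(C)=C/C/C=C(/Br)C
F2 | step 8 | tert-butyl 2-(4,4,5,5-tetramethyl-1,3,2-dioxaborolan-2-yl)prop-2-enoate | C=C(B1OC(C)(C)C(C)(C)O1)C(=O)OC(C)(C)C
F3 | step 10 | (1R,4E,7E,11S,12R)-11-acetoxy-3-oxocembra-4,7,15(17)-trien-16,12-olide | C=C1C(=O)O[C@]2(C)CC[C@@H]1CC(=O)/C(C)=C/C/C=C(\C)CC[C@@H]2OC(C)=O
F4 | step 3 | (6E,9E)-3,10-dibromo-2,6-dimethylundeca-6,9-dien-2-ol (racemic) | CC(C)(O)C(Br)CC/C(C)=C/C/C=C(/Br)C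
F5 | step 3 | 3-[(3E,6E)-7-bromo-3-methylocta-3,6-dien-1-yl]-2,2-dimethyloxirane (racemic) | CC1(C)OC1CC/C(C)=C/C/C=C(/Br)C
F6 | step 3 | (4E,7E)-8-bromo-4-methylnona-4,7-dienal | O=CCC/C(C)=C/C/C=C(/Br)C
F7 | step 3 | ethyl (2E,6E,9E)-10-bromo-2,6-dimethylundeca-2,6,9-trienoate | CCOC(=O)/C(C)=C/CC/C(C)=C/C/C=C(/Br)C
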